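**Retrosynthetic overview**
The target is a trans-(2S,3S)-2-aryl-3-methyl-2,3-dihydrobenzofuran; the last operations are silyl removal from the ring B phenol and Suzuki introduction of the (E)-propenyl group at C5 of ring A.
The strategy rests on C3, a methyl-bearing benzylic carbon of ring A ortho to the ring oxygen O1 (the retron of an ortho-quinone methide), and on C2, a single carbon bonded to O1 and carrying ring B (a one-carbon ylide synthon); ring C is cut at C2–C3 and O1–C2, a formal [4+1] annulation.
Partners: a racemic 2-(1-tosylethyl)phenol from 5-bromo-o-vanillin (MeMgBr, then sulfinic acid) and a C2-symmetric benzylic thiolanium salt from 3-hydroxy-4,5-dimethoxybenzaldehyde (silylation, reduction, bromination) and (2S,5S)-2,5-dimethylthiolane (from (2R,5R)-hexane-2,5-diol).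
Ring order: rings A and B are bought; the dihydrofuran ring C is the only ring formed, in the annulation, which also sets both stereocentres.

Key step: step 9

Assumption (remark on the chemistry): the face selectivity of the benzylide is taken from the established epoxidation behaviour of 2,5-dimethylthiolane benzylides, where the (2R,5R)-thiolane leads to (S,S)-stilbene oxide; because ring B outranks C3 at C2 of the target, whereas the carbonyl-derived carbon outranks phenyl in the epoxide, the same spatial course requires the (2S,5S)-thiolane, hence (2R,5R)-hexane-2,5-diol, for the (2S,3S) target; the ortho-quinone methide is drawn as its E isomer.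

**Route**

Step 1
Reactants: 1 5-bromo-2-hydroxy-3-methoxybenzaldehyde
Product: 2 racemic 4-bromo-2-(1-hydroxyethyl)-6-methoxyphenol
Conditions: MeMgBr (2.5 equiv), THF, 0 °C to rt; aq. NH4Cl
Reagents that add atoms: methylmagnesium bromide, C[Mg]Br
Why: Grignard addition to the aldehyde, the first equivalent being spent on the phenol; the aryl bromide is inert to MeMgBr at this temperature and the racemic carbinol centre is erased in step 9.

Step 2
Reactants: 2 racemic 4-bromo-2-(1-hydroxyethyl)-6-methoxyphenol
Product: 3 racemic 4-bromo-2-methoxy-6-[1-(4-methylbenzenesulfonyl)ethyl]phenol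
Conditions: p-TolSO2H (1.5 equiv), CH2Cl2, rt
Reagents that add atoms: p-toluenesulfinic acid, Cc1ccc(cc1)S(=O)O
Why: Acid-promoted SN1 substitution of the ortho-hydroxybenzylic alcohol (through the protonated ortho-quinone methide) with S-attack of the sulfinate, the standard preparation of 2-(1-tosylalkyl)phenols.

Step 3
Reactants: 4 3-hydroxy-4,5-dimethoxybenzaldehyde
Product: 5 3,4-dimethoxy-5-(triisopropylsilyloxy)benzaldehyde
Conditions: TIPSCl, imidazole, DMF, rt
Reagents that add atoms: triisopropylsilyl chloride, CC(C)[Si](Cl)(C(C)C)C(C)C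
Why: Imidazole-mediated O-silylation of the phenol; the bulky silyl ether masks the ring B phenol against the carbonate base and the electrophilic methide of step 9.

Step 4
Reactants: 5 3,4-dimethoxy-5-(triisopropylsilyloxy)benzaldehyde
Product: 6 [3,4-dimethoxy-5-(triisopropylsilyloxy)phenyl]methanol
Conditions: NaBH4, MeOH, 0 °C
Reagents that add atoms: none
Why: Borohydride reduction of the aldehyde, which leaves the aryl silyl ether untouched.

Step 5
Reactants: 6 [3,4-dimethoxy-5-(triisopropylsilyloxy)phenyl]methanol
Product: 7 [5-(bromomethyl)-2,3-dimethoxyphenoxy]triisopropylsilane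
Conditions: PBr3 (0.4 equiv), CH2Cl2, 0 °C; used without storage
Reagents that add atoms: phosphorus tribromide, BrP(Br)Br
Why: Conversion of an electron-rich benzylic alcohol into the bromide through its phosphite ester, fast at 0 °C, with the aryl silyl ether stable to the brief acidic conditions.

Step 6
Reactants: 8 (2R,5R)-hexane-2,5-diol
Product: 9 (2R,5R)-hexane-2,5-diyl dimethanesulfonate
Conditions: MsCl, Et3N, CH2Cl2, −10 °C
Reagents that add atoms: methanesulfonyl chloride, CS(=O)(=O)Cl
Why: O-sulfonylation forms only O–S bonds, so both carbinol centres keep their configuration.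

Step 7
Reactants: 9 (2R,5R)-hexane-2,5-diyl dimethanesulfonate
Product: 10 (2S,5S)-2,5-dimethylthiolane
Conditions: Na2S·9H2O, EtOH, rt; distillation
Reagents that add atoms: sodium sulfide, [Na+].[Na+].[S-2]
Why: Double SN2 displacement by sulfide (inter- then intramolecular, 5-exo-tet) inverts both centres, so the (R,R)-dimesylate gives the (S,S)-thiolane; this is the known route to C2-symmetric 2,5-dialkylthiolanes.

Step 8
Reactants: 7 [5-(bromomethyl)-2,3-dimethoxyphenoxy]triisopropylsilane; 10 (2S,5S)-2,5-dimethylthiolane
Product: 11 (2S,5S)-1-{[3,4-dimethoxy-5-(triisopropylsilyloxy)phenyl]methyl}-2,5-dimethylthiolan-1-ium tetrafluoroborate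
Conditions: AgBF4 (1.0 equiv), 10 (1.5 equiv), CH2Cl2, 0 °C to rt, dark
Reagents that add atoms: silver tetrafluoroborate, [Ag+].F[B-](F)(F)F
Why: Silver-assisted S-alkylation of the sulfide by the benzylic bromide, made irreversible by precipitation of AgBr and the non-nucleophilic counter-ion; the two sulfur lone pairs are homotopic, so a single sulfonium salt forms.

Step 9
Reactants: 3 racemic 4-bromo-2-methoxy-6-[1-(4-methylbenzenesulfonyl)ethyl]phenol; 11 (2S,5S)-1-{[3,4-dimethoxy-5-(triisopropylsilyloxy)phenyl]methyl}-2,5-dimethylthiolan-1-ium tetrafluoroborate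
Product: 15 (2S,3S)-5-bromo-2-[3,4-dimethoxy-5-(triisopropylsilyloxy)phenyl]-7-methoxy-3-methyl-2,3-dihydro-1-benzofuran, via ortho-quinone methide 12 (not isolated), via benzylic sulfonium ylide 13 (not isolated), via phenoxide sulfonium betaine 14 (not isolated)
Conditions: 11 (1.3 equiv), Cs2CO3 (3 equiv), CH2Cl2, 0 °C to rt
Reagents that add atoms: none
Why: Cs2CO3 deprotonates phenol 3, whose phenoxide expels p-toluenesulfinate (E1cB) to give ortho-quinone methide 12, and deprotonates the benzylic CH2 of salt 11 to give ylide 13; the ylide carbon adds to the exocyclic methide carbon (bond C2–C3, ring A rearomatises) to give betaine 14, and the phenoxide then displaces the thiolane at C2 (bond O1–C2). The closest known reaction type is the formal [4+1] annulation of ortho-quinone methides released from 2-(1-tosylalkyl)phenols with sulfonium ylides to trans-2,3-dihydrobenzofurans, joined here to the benzylide chemistry of C2-symmetric 2,5-dimethylthiolane known from asymmetric epoxidation. Ring C closes by a 5-exo-tet SN2 displacement with inversion at C2. C2 is controlled by the thiolane: the ylide keeps ring B away from the thiolane ring, the ring methyl cis to the ylide carbon blocks one face, and attack of the methide on the open face followed by inversion should give 2S with the (2S,5S) auxiliary. C3 is set relative to C2 in the C–C bond formation, through the open transition state that keeps ring B and the C3 methyl apart and leads to the betaine that closes to the trans (2S,3S) ring. The step needs C-alkylation of the methide by the ylide to outrun methide dimerisation, tautomerisation to the vinylphenol and benzyl transfer from 11 to sulfinate, which the base-limited release of both partners at low stationary concentration and the reversibility of sulfinate addition to 12 are expected to secure.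

Step 10
Reactants: 15 (2S,3S)-5-bromo-2-[3,4-dimethoxy-5-(triisopropylsilyloxy)phenyl]-7-methoxy-3-methyl-2,3-dihydro-1-benzofuran; 16 potassium (E)-prop-1-enyltrifluoroborate
Product: 17 (2S,3S)-2-[3,4-dimethoxy-5-(triisopropylsilyloxy)phenyl]-7-methoxy-3-methyl-5-[(E)-prop-1-enyl]-2,3-dihydro-1-benzofuran
Conditions: PdCl2(dppf) (5 mol%), Cs2CO3 (3 equiv), THF/H2O (10:1), 80 °C
Reagents that add atoms: none
Why: Suzuki–Miyaura coupling of the aryl bromide with the alkenyltrifluoroborate (hydrolysed in the flask to the boronic acid) proceeds with retention of the E geometry and does not touch the two stereocentres; partial loss of the silyl group here would be of no consequence because step 11 removes it.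

Step 11
Reactants: 17 (2S,3S)-2-[3,4-dimethoxy-5-(triisopropylsilyloxy)phenyl]-7-methoxy-3-methyl-5-[(E)-prop-1-enyl]-2,3-dihydro-1-benzofuran
Product: 18 5-[(2S,3S)-7-methoxy-3-methyl-5-[(E)-prop-1-enyl]-2,3-dihydro-1-benzofuran-2-yl]-2,3-dimethoxyphenol (target)
Conditions: TBAF (1.2 equiv), AcOH (1.2 equiv), THF, 0 °C
Reagents that add atoms: none
Why: Fluoride-induced cleavage of the aryl silyl ether (Si–F bond formation), buffered with acetic acid so that the propenyl arene and the benzylic ether at C2 see no strong base.

**Compound list**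
1 | 5-bromo-2-hydroxy-3-methoxybenzaldehyde | O=Cc1cc(Br)cc(OC)c1O | starting material
2 | racemic 4-bromo-2-(1-hydroxyethyl)-6-methoxyphenol | CC(O)c1cc(Br)cc(OC)c1O | intermediate
3 | racemic 4-bromo-2-methoxy-6-[1-(4-methylbenzenesulfonyl)ethyl]phenol | Cc1ccc(cc1)S(=O)(=O)C(C)c1cc(Br)cc(OC)c1O | intermediate
4 | 3-hydroxy-4,5-dimethoxybenzaldehyde | O=Cc1cc(O)c(OC)c(OC)c1 | starting material
5 | 3,4-dimethoxy-5-(triisopropylsilyloxy)benzaldehyde | O=Cc1cc(O[Si](C(C)C)(C(C)C)C(C)C)c(OC)c(OC)c1 | intermediate
6 | [3,4-dimethoxy-5-(triisopropylsilyloxy)phenyl]methanol | OCc1cc(O[Si](C(C)C)(C(C)C)C(C)C)c(OC)c(OC)c1 | intermediate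
7 | [5-(bromomethyl)-2,3-dimethoxyphenoxy]triisopropylsilane | BrCc1cc(O[Si](C(C)C)(C(C)C)C(C)C)c(OC)c(OC)c1 | intermediate
8 | (2R,5R)-hexane-2,5-diol | C[C@@H](O)CC[C@@H](C)O | starting material
9 | (2R,5R)-hexane-2,5-diyl dimethanesulfonate | C[C@@H](OS(C)(=O)=O)CC[C@@H](C)OS(C)(=O)=O | intermediate
10 | (2S,5S)-2,5-dimethylthiolane | C[C@H]1CC[C@H](C)S1 | intermediate
11 | (2S,5S)-1-{[3,4-dimethoxy-5-(triisopropylsilyloxy)phenyl]methyl}-2,5-dimethylthiolan-1-ium tetrafluoroborate | C[C@H]1CC[C@H](C)[S+]1Cc1cc(O[Si](C(C)C)(C(C)C)C(C)C)c(OC)c(OC)c1.F[B-](F)(F)F | intermediate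
12 | (E)-4-bromo-6-ethylidene-2-methoxycyclohexa-2,4-dien-1-one (ortho-quinone methide) | C/C=C1\C=C(Br)C=C(OC)C1=O | intermediate
13 | (2S,5S)-2,5-dimethylthiolan-1-ium-1-yl [3,4-dimethoxy-5-(triisopropylsilyloxy)phenyl]methanide (ylide) | C[C@H]1CC[C@H](C)[S+]1[CH-]c1cc(O[Si](C(C)C)(C(C)C)C(C)C)c(OC)c(OC)c1 | intermediate
14 | 4-bromo-2-{(1R,2S)-1-[3,4-dimethoxy-5-(triisopropylsilyloxy)phenyl]-1-[(2S,5S)-2,5-dimethylthiolan-1-ium-1-yl]propan-2-yl}-6-methoxyphenolate (betaine) | [O-]c1c(OC)cc(Br)cc1[C@H](C)[C@H](c1cc(O[Si](C(C)C)(C(C)C)C(C)C)c(OC)c(OC)c1)[S+]1[C@@H](C)CC[C@@H]1C | intermediate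
15 | (2S,3S)-5-bromo-2-[3,4-dimethoxy-5-(triisopropylsilyloxy)phenyl]-7-methoxy-3-methyl-2,3-dihydro-1-benzofuran | Brc1cc(OC)c2c(c1)[C@H](C)[C@@H](c1cc(O[Si](C(C)C)(C(C)C)C(C)C)c(OC)c(OC)c1)O2 | intermediate
16 | potassium (E)-prop-1-enyltrifluoroborate | C/C=C/[B-](F)(F)F.[K+] | starting material
17 | (2S,3S)-2-[3,4-dimethoxy-5-(triisopropylsilyloxy)phenyl]-7-methoxy-3-methyl-5-[(E)-prop-1-enyl]-2,3-dihydro-1-benzofuran | C/C=C/c1cc(OC)c2c(c1)[C@H](C)[C@@H](c1cc(O[Si](C(C)C)(C(C)C)C(C)C)c(OC)c(OC)c1)O2 | intermediate
18 | 5-[(2S,3S)-7-methoxy-3-methyl-5-[(E)-prop-1-enyl]-2,3-dihydro-1-benzofuran-2-yl]-2,3-dimethoxyphenol | C/C=C/c1cc(OC)c2c(c1)[C@H](C)[C@@H](c1cc(O)c(OC)c(OC)c1)O2 | target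

**Step count**
Total: 11 steps. Longest linear sequence: 7 steps (steps 3, 4, 5, 8, 9, 10 and 11, from 4).

**Steps most likely to fail**

1. Step 9. The conjugate addition restores aromaticity and is therefore probably irreversible, so both the face discrimination at the ylide carbon and the trans preference must be won kinetically. Either may be insufficient. Salt 11 may also be lost by benzyl transfer to sulfinate, and the methide may tautomerise to a vinylphenol. The fallback gives up auxiliary control and separates enantiomers; it sets out from bromide 7 and sulfone 3. Bromide 7 alkylates tetrahydrothiophene (AgBF4, CH2Cl2) to give the achiral salt 1-{[3,4-dimethoxy-5-(triisopropylsilyloxy)phenyl]methyl}thiolan-1-ium tetrafluoroborate F1. This inexpensive salt can be used in larger excess with 3 and Cs2CO3 in CH2Cl2 to give the racemic trans-5-bromo-2-aryl-7-methoxy-3-methyl-2,3-dihydrobenzofuran F2, any cis isomer being removed on silica. Preparative HPLC or SFC on a cellulose tris(3,5-dimethylphenylcarbamate) stationary phase then separates the enantiomers. The (2S,3S) enantiomer is 15, where the route is rejoined before step 10.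

2. Step 8. Silver-promoted ionisation of the very electron-rich benzylic bromide may lead to self-alkylation of the arene, and the salt may dealkylate reversibly on handling. The fallback sets out from alcohol 6 and thiolane 10. Treatment of the two with HBF4·OEt2 in CH2Cl2 at 0 °C alkylates the sulfide directly through the para-methoxy-stabilised benzylic cation and delivers 11 with water as the only by-product. Bromide 7 and the silver salt are thus avoided, and the route is rejoined at 11.

3. Step 10. Oxidative addition at the electron-rich aryl bromide may be slow, leaving time for protodeboronation of the propenyl boron reagent and hydrodebromination under the aqueous basic conditions. The fallback sets out from 15 and is base-free. Stille coupling with allyltributylstannane (Pd(PPh3)4, toluene, 100 °C) gives (2S,3S)-5-allyl-2-[3,4-dimethoxy-5-(triisopropylsilyloxy)phenyl]-7-methoxy-3-methyl-2,3-dihydro-1-benzofuran F3. Isomerisation of the allyl group with PdCl2(MeCN)2 (cat.) in CH2Cl2 at rt then moves the double bond into conjugation and gives the thermodynamically favoured (E)-propenyl compound 17, where the route is rejoined before step 11.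

**Further compounds**
F1 | step 9 | 1-{[3,4-dimethoxy-5-(triisopropylsilyloxy)phenyl]methyl}thiolan-1-ium tetrafluoroborate | C1CC[S+](C1)Cc1cc(O[Si](C(C)C)(C(C)C)C(C)C)c(OC)c(OC)c1.F[B-](F)(F)F
F2 | step 9 | racemic trans-5-bromo-2-[3,4-dimethoxy-5-(triisopropylsilyloxy)phenyl]-7-methoxy-3-methyl-2,3-dihydro-1-benzofuran (1:1 mixture of the (2S,3S) and (2R,3R) enantiomers) | Brc1cc(OC)c2c(c1)[C@H](C)[C@@H](c1cc(O[Si](C(C)C)(C(C)C)C(C)C)c(OC)c(OC)c1)O2.Brc1cc(OC)c2c(c1)[C@@H](C)[C@H](c1cc(O[Si](C(C)C)(C(C)C)C(C)C)c(OC)c(OC)c1)O2
F0 | step 8 | none | none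
F3 | step 10 | (2S,3S)-5-allyl-2-[3,4-dimethoxy-5-(triisopropylsilyloxy)phenyl]-7-methoxy-3-methyl-2,3-dihydro-1-benzofuran | C=CCc1cc(OC)c2c(c1)[C@H](C)[C@@H](c1cc(O[Si](C(C)C)(C(C)C)C(C)C)c(OC)c(OC)c1)O2
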